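**Retrosynthetic overview**
1. The target comes from NaBH4 reduction of the ring-B aldehyde; before that, the aldehyde serves as the ortho activator for the ether coupling.
2. The diaryl ether C–O bond comes from a Cu-catalysed Ullmann coupling of methyl 2,6-dihydroxy-4-methylbenzoate (symmetric diol, so mono-arylation needs no protecting group) with 2-bromo-5-methoxy-3-prenyloxybenzaldehyde.
3. Ring A is the only ring built and is formed first: Dieckmann closure of dimethyl 5-methyl-3-oxoheptanedioate to the 2-carbomethoxy-5-methylcyclohexane-1,3-dione, then dehydrogenation to the resorcinol ester.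
4. Key C–C bond: an intermolecular decarboxylative Claisen condensation joins the C6 acid chloride of monomethyl 3-methylglutarate with the C2 unit potassium methyl malonate.
5. Ring B is bought as an arene (3-hydroxy-5-methoxybenzaldehyde) and elaborated by acetylation, bromination para to OMe, deacetylation and O-prenylation.

Assumption: the target has no stereocentre and no stereogenic double bond, so it is achiral and needs no stereocontrol; the chiral intermediates 2, 3, 5, 6 and 7 are used as racemates, and their stereocentre disappears on aromatisation.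

**Route**

Step 1
Reactants: 1 3-methylglutaric anhydride
Product: 2 5-methoxy-3-methyl-5-oxopentanoic acid (monomethyl 3-methylglutarate, racemic)
Conditions: MeOH, reflux, 3 h; evaporate
Reagents that add atoms: methanol, CO
Why: Alcoholysis of a symmetric cyclic anhydride stops cleanly at the half-ester and can give only one constitutional product.

Step 2
Reactants: 2 5-methoxy-3-methyl-5-oxopentanoic acid
Product: 3 methyl 5-chloro-3-methyl-5-oxopentanoate (racemic)
Conditions: (COCl)2, cat. DMF, CH2Cl2, 0 °C to rt; evaporate
Reagents that add atoms: oxalyl chloride, O=C(Cl)C(=O)Cl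
Why: Vilsmeier-type acid chloride formation is mild enough to leave the methyl ester untouched and gives volatile by-products only.

Step 3
Reactants: 3 methyl 5-chloro-3-methyl-5-oxopentanoate; 4 potassium methyl malonate
Product: 6 dimethyl 5-methyl-3-oxoheptanedioate, via acylmalonic half-ester 5 (not isolated)
Conditions: 4 (2.1 equiv), MgCl2, Et3N, MeCN, rt, 2 h; then 3, 0 °C to rt, 12 h; 1 M HCl
Reagents that add atoms: none
Why: In this intermolecular decarboxylative Claisen condensation (Masamune–Brooks type) the magnesium enolate of the malonate half-ester is C-acylated by the acid chloride and then loses CO2, which makes the step irreversible and prevents double acylation.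

Step 4
Reactants: 6 dimethyl 5-methyl-3-oxoheptanedioate
Product: 7 methyl 2-hydroxy-4-methyl-6-oxocyclohex-1-ene-1-carboxylate (enol form of methyl 4-methyl-2,6-dioxocyclohexane-1-carboxylate, racemic)
Conditions: NaOMe (2.2 equiv), MeOH, reflux, 4 h; then aq. HCl, 0 °C
Reagents that add atoms: none
Why: In this Dieckmann condensation the stabilised β-keto ester enolate (C2) attacks the remote ester in a 6-exo closure, and the very acidic 2-acyl-1,3-dione product is held as its enolate, which drives the equilibrium to this regioisomer.

Step 5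
Reactants: 7 methyl 2-hydroxy-4-methyl-6-oxocyclohex-1-ene-1-carboxylate
Product: 8 methyl 2,6-dihydroxy-4-methylbenzoate
Conditions: Hg(OAc)2, NaOAc, AcOH, reflux, 3 h
Reagents that add atoms: none
Why: Mercuric acetate dehydrogenation of a 2-acylcyclohexane-1,3-dione proceeds by α-mercuration of the enol and loss of Hg(0) and AcOH to a cyclohexenedione that tautomerises to the resorcinol, removing the only stereocentre.

Step 6
Reactants: 9 3-hydroxy-5-methoxybenzaldehyde
Product: 10 3-formyl-5-methoxyphenyl acetate
Conditions: Ac2O, pyridine, cat. DMAP, CH2Cl2, rt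
Reagents that add atoms: acetic anhydride, CC(=O)OC(C)=O
Why: O-Acetylation turns the phenol oxygen into a weak donor so that the methoxy group alone directs the next electrophilic substitution.

Step 7
Reactants: 10 3-formyl-5-methoxyphenyl acetate
Product: 11 2-bromo-3-formyl-5-methoxyphenyl acetate
Conditions: NBS (1.05 equiv), DMF, rt, dark
Reagents that add atoms: N-bromosuccinimide, O=C1CCC(=O)N1Br
Why: Electrophilic aromatic bromination goes para to the strongest donor (OMe), which is the position between CHO and OAc, as in the bromination of 3-methoxybenzaldehyde.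

Step 8
Reactants: 11 2-bromo-3-formyl-5-methoxyphenyl acetate
Product: 12 2-bromo-3-hydroxy-5-methoxybenzaldehyde
Conditions: K2CO3 (0.2 equiv), MeOH, 0 °C to rt, 1 h
Reagents that add atoms: none
Why: Base-catalysed transesterification of an aryl acetate (an activated ester) with methanol is fast and leaves the aldehyde and the aryl bromide alone.

Step 9
Reactants: 12 2-bromo-3-hydroxy-5-methoxybenzaldehyde
Product: 13 2-bromo-5-methoxy-3-[(3-methylbut-2-en-1-yl)oxy]benzaldehyde
Conditions: prenyl bromide (1.2 equiv), K2CO3, DMF, rt
Reagents that add atoms: prenyl bromide (1-bromo-3-methylbut-2-ene), CC(C)=CCBr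
Why: Williamson O-alkylation of the phenoxide with a primary allylic bromide is clean SN2 at the unsubstituted terminus.

Step 10
Reactants: 8 methyl 2,6-dihydroxy-4-methylbenzoate (2.0 equiv); 13 2-bromo-5-methoxy-3-[(3-methylbut-2-en-1-yl)oxy]benzaldehyde
Product: 14 methyl 2-{2-formyl-4-methoxy-6-[(3-methylbut-2-en-1-yl)oxy]phenoxy}-6-hydroxy-4-methylbenzoate
Conditions: CuI (10 mol%), picolinic acid (20 mol%), K3PO4 (3 equiv), DMSO, 90 °C, Ar, 24 h
Reagents that add atoms: none
Why: In this Ullmann-type Cu(I)-catalysed O-arylation the ortho-formyl group activates the hindered C–Br bond, and because 8 is a symmetric diol used in excess, mono-arylation leaves the second (ester-chelated) OH free as the target requires.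

Step 11
Reactants: 14 methyl 2-{2-formyl-4-methoxy-6-[(3-methylbut-2-en-1-yl)oxy]phenoxy}-6-hydroxy-4-methylbenzoate
Product: 15 methyl 2-hydroxy-6-{2-(hydroxymethyl)-4-methoxy-6-[(3-methylbut-2-en-1-yl)oxy]phenoxy}-4-methylbenzoate (target)
Conditions: NaBH4 (1.0 equiv), THF/MeOH, 0 °C, 30 min; aq. NH4Cl
Reagents that add atoms: none
Why: Borohydride reduction is chemoselective for the aryl aldehyde over the hindered, phenol-chelated methyl ester and does not touch the prenyl alkene.

**Compound list**
1 | 3-methylglutaric anhydride (4-methyloxane-2,6-dione) | CC1CC(=O)OC(=O)C1 | starting material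
2 | 5-methoxy-3-methyl-5-oxopentanoic acid (racemic) | COC(=O)CC(C)CC(=O)O | intermediate
3 | methyl 5-chloro-3-methyl-5-oxopentanoate (racemic) | COC(=O)CC(C)CC(=O)Cl | intermediate
4 | potassium methyl malonate (potassium 3-methoxy-3-oxopropanoate) | COC(=O)CC(=O)[O-].[K+] | starting material
5 | 7-methoxy-2-(methoxycarbonyl)-5-methyl-3,7-dioxoheptanoic acid (acylmalonic half-ester, neutral form, diastereomer mixture) | COC(=O)CC(C)CC(=O)C(C(=O)O)C(=O)OC | intermediate (not isolated)
6 | dimethyl 5-methyl-3-oxoheptanedioate (racemic) | COC(=O)CC(=O)CC(C)CC(=O)OC | intermediate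
7 | methyl 2-hydroxy-4-methyl-6-oxocyclohex-1-ene-1-carboxylate (racemic) | COC(=O)C1=C(O)CC(C)CC1=O | intermediate
8 | methyl 2,6-dihydroxy-4-methylbenzoate | COC(=O)c1c(O)cc(C)cc1O | intermediate
9 | 3-hydroxy-5-methoxybenzaldehyde | COc1cc(O)cc(C=O)c1 | starting material
10 | 3-formyl-5-methoxyphenyl acetate | CC(=O)Oc1cc(OC)cc(C=O)c1 | intermediate
11 | 2-bromo-3-formyl-5-methoxyphenyl acetate | CC(=O)Oc1cc(OC)cc(C=O)c1Br | intermediate
12 | 2-bromo-3-hydroxy-5-methoxybenzaldehyde | COc1cc(O)c(Br)c(C=O)c1 | intermediate
13 | 2-bromo-5-methoxy-3-[(3-methylbut-2-en-1-yl)oxy]benzaldehyde | COc1cc(OCC=C(C)C)c(Br)c(C=O)c1 | intermediate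
14 | methyl 2-{2-formyl-4-methoxy-6-[(3-methylbut-2-en-1-yl)oxy]phenoxy}-6-hydroxy-4-methylbenzoate | COC(=O)c1c(O)cc(C)cc1Oc1c(C=O)cc(OC)cc1OCC=C(C)C | intermediate
15 | methyl 2-hydroxy-6-{2-(hydroxymethyl)-4-methoxy-6-[(3-methylbut-2-en-1-yl)oxy]phenoxy}-4-methylbenzoate | COC(=O)c1c(O)cc(C)cc1Oc1c(CO)cc(OC)cc1OCC=C(C)C | target

**Summary**
Total step count: 11. Longest linear sequence: 7 steps (steps 1, 2, 3, 4, 5, 10, 11).

Three steps most likely to fail:

Step 10 (Ullmann coupling of a di-ortho-substituted bromide with an ester-chelated phenol). The fallback sets out from 13 and comes back to the route at 15. Pinnick oxidation of 13 (NaClO2, NaH2PO4, excess 2-methyl-2-butene, t-BuOH/H2O) gives 2-bromo-5-methoxy-3-[(3-methylbut-2-en-1-yl)oxy]benzoic acid F2. The ortho-carboxylate-accelerated Ullmann condensation of F2 with 8 (CuI, Cs2CO3, DMF, 100 °C) gives 2-[3-hydroxy-2-(methoxycarbonyl)-5-methylphenoxy]-5-methoxy-3-[(3-methylbut-2-en-1-yl)oxy]benzoic acid F3. Activation of F3 with CDI in THF gives the acyl imidazolide methyl 2-hydroxy-6-{2-(1H-imidazole-1-carbonyl)-4-methoxy-6-[(3-methylbut-2-en-1-yl)oxy]phenoxy}-4-methylbenzoate F4, which is not isolated and is reduced with NaBH4 in THF/H2O at 0 °C to 15; the methyl ester and the alkene stay intact.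

Step 5 (dehydrogenation of the triketone; over-oxidation or incomplete conversion). The fallback sets out from 7 and comes back to the route at 8. Bromine (3 equiv) in AcOH aromatises 7 by α-bromination and loss of HBr and brominates both free ring positions, giving methyl 3,5-dibromo-2,6-dihydroxy-4-methylbenzoate F1. Hydrogenolysis of F1 (H2, Pd/C, NaOAc, MeOH) removes both bromines and returns 8.

Step 7 (regiochemistry of the bromination; attack ortho to OMe would give isomers). The fallback sets out from 9 and comes back to the route at 12, bypassing 10 and 11. The free phenol 9 is brominated with NBS and catalytic diisopropylamine in CH2Cl2 at 0 °C; the amine-mediated delivery is ortho to OH, and of the two ortho positions the one between OH and CHO is also para to OMe. This fallback makes no new compound (F0).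

**Further compounds**
F1 | step 5 | methyl 3,5-dibromo-2,6-dihydroxy-4-methylbenzoate | COC(=O)c1c(O)c(Br)c(C)c(Br)c1O
F0 | step 7 | none | none
F2 | step 10 | 2-bromo-5-methoxy-3-[(3-methylbut-2-en-1-yl)oxy]benzoic acid | COc1cc(OCC=C(C)C)c(Br)c(C(=O)O)c1
F3 | step 10 | 2-[3-hydroxy-2-(methoxycarbonyl)-5-methylphenoxy]-5-methoxy-3-[(3-methylbut-2-en-1-yl)oxy]benzoic acid | COC(=O)c1c(O)cc(C)cc1Oc1c(C(=O)O)cc(OC)cc1OCC=C(C)C
F4 | step 10 | methyl 2-hydroxy-6-{2-(1H-imidazole-1-carbonyl)-4-methoxy-6-[(3-methylbut-2-en-1-yl)oxy]phenoxy}-4-methylbenzoate | COC(=O)c1c(O)cc(C)cc1Oc1c(C(=O)n2ccnc2)cc(OC)cc1OCC=C(C)C
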